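The constants used here come from no measurement.

Watch the trapped intermediate.

    starting material ⇌ intermediate A (K1 = 0.47, k1 = 0.073 s⁻¹)
    intermediate A → target (k2 = 0.26 s⁻¹)
    starting material → side product A (k3 = 0.15 s⁻¹)
    intermediate A ⇌ intermediate B (K4 = 0.45, k4 = 0.24 s⁻¹)
    intermediate B → side product B (k5 = 0.0066 s⁻¹)
    solid substrate ⇌ starting material, rate k6*(cs6 - [starting material]) while solid is left; crystals form when [starting material] > cs6 (cs6 = 0.090 mM, k6 = 0.25 s⁻¹)
    capture agent + intermediate B → trapped intermediate (k7 = 540 M⁻¹ s⁻¹)

| setting | amber | ochre | grey | blue |
|---|---|---|---|---|
| solid substrate | 0.20 mM | 0.20 mM | 0.20 mM | 0.20 mM |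
| capture agent | 0.0100 mM | 0.0300 mM | 0.100 mM | 0.250 mM |
| time | 20 s | 20 s | 20 s | 20 s |

* amount of target at the end, in percent of the solid substrate charged for amber, ochre, grey, blue, in this order
* the course of these numbers from the first flask to the last (falls, then rises / rises, then falls / rises all the way / falls all the way / hardly changes)

- as a solid, counted per litre of solution: solid substrate
- at the start none of the solid substrate is in solution
- "hardly changes" means that all values lie within two and a half points (for a concentration: within two and a half percent of the largest)
- run time (amber): 20 s

Target forms from intermediate A, but the capture agent reaches intermediate B, so the row turns on how much material leaks sideways through intermediate B. Intermediate B goes back to intermediate A with 0.533 s⁻¹, the forward constant over the equilibrium constant, and it goes to side product B with 0.0066 s⁻¹, far less than the way back. Capture in blue adds 0.135 s⁻¹, taken as pseudo-first-order there on the assumption that the capture agent stays near its charge.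

So intermediate B in blue lives 1.48 s, much shorter than the run of 20 s, and its curve can be replaced by its mean: the mean of intermediate A times the forward constant times that lifetime. Target made is its constant times the mean of intermediate A times the time, and trapped intermediate is the capture term times the mean of intermediate B times the time, so mean and time cancel.

What remains is the trapping ratio ρ, trapped intermediate made per target made, which in blue is 0.185. The same reckoning gives 0.00914 in amber and 0.0839 in grey. But intermediate B lags by its lifetime, an error of about 7.40% of the run in blue, so a reading at the end should sit slightly below ρ. This reckoning stops there: ρ divides the flow and gives no row.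

The forecast gives 16.2%, 16%, 15.6% and 15.2%, a course that hardly changes, on the ground that “Capture only drains intermediate B, which is a small side reservoir that mostly returns to A”. On its blue target, ρ puts trapped intermediate near 2.81% of the charge, before the lag is counted.

Target ends at 16.0%, 15.9%, 15.6% and 15.0%, a course that hardly changes, and the local order in capture agent in blue is −0.054. Blue holds 2.50% of trapped intermediate against 15.0% of target at 20.0 s, a reading of 0.167, lower than its ρ of 0.185; at 200 s the reading is 0.182. Grey, with ρ of 0.0839 and 98% of its capture agent left, reads 0.0742 at 20.0 s and 0.0825 at 200 s.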